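**Retrosynthetic overview**
- Target ⇒ MOM cleavage and Steglich acylation of an (S)-configured quinone alcohol, itself from Teuber oxidation of a 1-naphthol (ring A becomes the quinone last).
- Side chain ⇒ the C1'–C2' bond is made by asymmetric allylboration of a 2-naphthaldehyde (sets S), then cross-metathesis builds the prenyl terminus.
- Naphthaldehyde ⇒ crossed Claisen formylation and DDQ aromatisation of an 8-oxygenated 5-methoxy-1-tetralone.
- OH/OMe differentiation ⇒ peri-carbonyl-directed BCl3 mono-demethylation of 5,8-dimethoxy-1-tetralone.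
- Ring order: ring B (benzenoid) is bought as 1,4-dimethoxybenzene; ring A is annulated by Friedel–Crafts succinoylation, reduction and cyclisation, then aromatised and finally oxidised.

Assumption: the single stereocentre of the SMILES is read as S (alkannin series); equivalents and temperatures are indicative.

**Step 1**
Reactants: 1 1,4-dimethoxybenzene; 2 succinic anhydride
Product: 3 4-(2,5-dimethoxyphenyl)-4-oxobutanoic acid
Conditions: AlCl3 (2.2 equiv), CH2Cl2–MeNO2, 0 °C → rt; aq HCl
Reagents that add atoms: none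
Why: Friedel–Crafts acylation of the symmetrical, electron-rich diether can occur at only one type of ring position, and the keto acid formed is deactivated towards a second acylation.

**Step 2**
Reactants: 3 4-(2,5-dimethoxyphenyl)-4-oxobutanoic acid
Product: 4 4-(2,5-dimethoxyphenyl)butanoic acid
Conditions: H2 (3 atm), 10% Pd/C, AcOH, cat. HClO4, 50 °C
Reagents that add atoms: none
Why: Acid-promoted catalytic hydrogenolysis of an aryl ketone to the methylene is facile on an electron-rich ring, while the acid and the aryl ethers are inert.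

**Step 3**
Reactants: 4 4-(2,5-dimethoxyphenyl)butanoic acid
Product: 5 5,8-dimethoxy-3,4-dihydronaphthalen-1(2H)-one
Conditions: polyphosphoric acid, 80 °C
Reagents that add atoms: none
Why: Intramolecular Friedel–Crafts acylation (Haworth cyclisation) can close only onto the single free ortho carbon, giving the six-membered ring A ketone.

**Step 4**
Reactants: 5 5,8-dimethoxy-3,4-dihydronaphthalen-1(2H)-one
Product: 7 8-hydroxy-5-methoxy-3,4-dihydronaphthalen-1(2H)-one, via aryloxydichloroborane chelate 6 (not isolated)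
Conditions: BCl3 (1.2 equiv), CH2Cl2, −78 → 0 °C; H2O
Reagents that add atoms: none
Why: In this chelation-controlled Lewis-acid ether cleavage BCl3 bridges the ketone oxygen and the peri 8-methoxy oxygen in a six-membered chelate, so chloride removes only that methyl and the remote 5-methoxy group survives.

**Step 5**
Reactants: 7 8-hydroxy-5-methoxy-3,4-dihydronaphthalen-1(2H)-one
Product: 8 5-methoxy-8-(methoxymethoxy)-3,4-dihydronaphthalen-1(2H)-one
Conditions: NaH (1.05 equiv), MOMCl, DMF, 0 °C → rt
Reagents that add atoms: chloromethyl methyl ether (MOMCl), COCCl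
Why: Williamson-type O-alkylation of the sodium phenoxide (far more acidic than the ketone α-CH) installs an acetal that tolerates base, DDQ, boranes, fluoride and Fremy's salt.

**Step 6**
Reactants: 8 5-methoxy-8-(methoxymethoxy)-3,4-dihydronaphthalen-1(2H)-one; 9 ethyl formate
Product: 10 (2Z)-2-(hydroxymethylidene)-5-methoxy-8-(methoxymethoxy)-3,4-dihydronaphthalen-1(2H)-one
Conditions: NaH, THF, cat. EtOH, 0 °C → rt; aq HCl
Reagents that add atoms: none
Why: In this crossed Claisen condensation the tetralone enolate is acylated by the non-enolisable formate, and formation of the stabilised β-dicarbonyl enolate drives the equilibrium.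

**Step 7**
Reactants: 10 (2Z)-2-(hydroxymethylidene)-5-methoxy-8-(methoxymethoxy)-3,4-dihydronaphthalen-1(2H)-one
Product: 11 1-hydroxy-5-methoxy-8-(methoxymethoxy)naphthalene-2-carbaldehyde
Conditions: DDQ (1.1 equiv), 1,4-dioxane, rt
Reagents that add atoms: none
Why: DDQ dehydrogenation (hydride abstraction at benzylic C4, then proton loss) aromatises ring A, driven by formation of the naphthalene and the hydrogen-bonded salicylaldehyde-type product.

**Step 8**
Reactants: 11 1-hydroxy-5-methoxy-8-(methoxymethoxy)naphthalene-2-carbaldehyde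
Product: 12 1-[(tert-butyldimethylsilyl)oxy]-5-methoxy-8-(methoxymethoxy)naphthalene-2-carbaldehyde
Conditions: TBSOTf, 2,6-lutidine, CH2Cl2, 0 °C
Reagents that add atoms: tert-butyldimethylsilyl trifluoromethanesulfonate (TBSOTf), CC(C)(C)[Si](C)(C)OS(=O)(=O)C(F)(F)F
Why: Silylation with the highly electrophilic triflate overcomes the hydrogen-bonded, peri-flanked naphthol and masks it for the allylboration.

**Step 9**
Reactants: 12 1-[(tert-butyldimethylsilyl)oxy]-5-methoxy-8-(methoxymethoxy)naphthalene-2-carbaldehyde; 13 (−)-B-allyldiisopinocampheylborane, (−)-Ipc2B(allyl), the antipode derived from (+)-α-pinene (commercial solution in pentane)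
Product: 15 (1S)-1-{1-[(tert-butyldimethylsilyl)oxy]-5-methoxy-8-(methoxymethoxy)naphthalen-2-yl}but-3-en-1-ol, via diisopinocampheylborinate ester 14 (not isolated)
Conditions: Et2O, −78 °C; then 30% H2O2, aq NaOAc, 0 °C → rt
Reagents that add atoms: none
Why: Brown asymmetric allylboration (carbonyl allylation) proceeds through a closed chair Zimmerman–Traxler transition state in which the (+)-α-pinene-derived isopinocampheyl groups direct allyl transfer to the Si face of the aryl aldehyde, setting the (S)-carbinol, and buffered peroxide releases the alcohol from the borinate.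

**Step 10**
Reactants: 15 (1S)-1-{1-[(tert-butyldimethylsilyl)oxy]-5-methoxy-8-(methoxymethoxy)naphthalen-2-yl}but-3-en-1-ol; 16 2-methyl-2-butene
Product: 17 (1S)-1-{1-[(tert-butyldimethylsilyl)oxy]-5-methoxy-8-(methoxymethoxy)naphthalen-2-yl}-4-methylpent-3-en-1-ol
Conditions: second-generation Grubbs catalyst RuCl2(=CHPh)(PCy3)(H2IMes) (5 mol %), 16 in large excess, CH2Cl2, 35 °C
Reagents that add atoms: none
Why: Olefin cross-metathesis with excess 2-methyl-2-butene converts the terminal vinyl group into the trisubstituted isopropylidene terminus, driven by loss of propene, and leaves the stereocentre untouched.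

**Step 11**
Reactants: 17 (1S)-1-{1-[(tert-butyldimethylsilyl)oxy]-5-methoxy-8-(methoxymethoxy)naphthalen-2-yl}-4-methylpent-3-en-1-ol
Product: 18 2-[(1S)-1-hydroxy-4-methylpent-3-en-1-yl]-5-methoxy-8-(methoxymethoxy)naphthalen-1-ol
Conditions: Bu4NF, AcOH (1.1 equiv each), THF, 0 °C
Reagents that add atoms: none
Why: Fluoride-mediated desilylation frees the naphthol under buffered, non-acidic conditions so the ortho-hydroxybenzylic alcohol is not ionised, and any silyl group that has migrated to the secondary oxygen is removed as well.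

**Step 12**
Reactants: 18 2-[(1S)-1-hydroxy-4-methylpent-3-en-1-yl]-5-methoxy-8-(methoxymethoxy)naphthalen-1-ol
Product: 19 2-[(1S)-1-hydroxy-4-methylpent-3-en-1-yl]-5-methoxy-8-(methoxymethoxy)naphthalene-1,4-dione
Conditions: K2[ON(SO3)2] (2.5 equiv), aq KH2PO4, acetone, 0 °C → rt
Reagents that add atoms: potassium nitrosodisulfonate (Fremy's salt), [K+].[K+].[O]N(S(=O)(=O)[O-])S(=O)(=O)[O-]
Why: Teuber oxidation with Fremy's radical converts a 1-naphthol with a free para position regiospecifically into the 1,4-naphthoquinone and leaves the diether ring B, the alcohol and the alkene alone.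

**Step 13**
Reactants: 19 2-[(1S)-1-hydroxy-4-methylpent-3-en-1-yl]-5-methoxy-8-(methoxymethoxy)naphthalene-1,4-dione; 20 3-methylbut-2-enoic acid (3,3-dimethylacrylic acid)
Product: 21 (1S)-1-[5-methoxy-8-(methoxymethoxy)-1,4-dioxo-1,4-dihydronaphthalen-2-yl]-4-methylpent-3-en-1-yl 3-methylbut-2-enoate
Conditions: DCC, DMAP (0.1 equiv), CH2Cl2, 0 °C → rt
Reagents that add atoms: none
Why: Steglich esterification of the only free hydroxyl proceeds with retention at the stereocentre, and carbodiimide activation avoids the ketene pathway that deconjugates the acid chloride.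

**Step 14**
Reactants: 21 (1S)-1-[5-methoxy-8-(methoxymethoxy)-1,4-dioxo-1,4-dihydronaphthalen-2-yl]-4-methylpent-3-en-1-yl 3-methylbut-2-enoate
Product: 22 (1S)-1-(8-hydroxy-5-methoxy-1,4-dioxo-1,4-dihydronaphthalen-2-yl)-4-methylpent-3-en-1-yl 3-methylbut-2-enoate (target)
Conditions: CF3CO2H–CH2Cl2 (1:10), 0 °C; aq NaHCO3
Reagents that add atoms: none
Why: In this acid-catalysed acetal hydrolysis the peri carbonyl makes the 8-oxygen a hydrogen-bond-stabilised leaving group, so the MOM ether cleaves under conditions that spare the methyl ether, the ester, the alkene and the stereocentre (no ionisation next to the electron-poor quinone).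

**Compound list**
1 | 1,4-dimethoxybenzene | COc1ccc(OC)cc1 | starting material
2 | succinic anhydride | O=C1CCC(=O)O1 | starting material
3 | 4-(2,5-dimethoxyphenyl)-4-oxobutanoic acid | COc1ccc(OC)c(C(=O)CCC(=O)O)c1 | intermediate
4 | 4-(2,5-dimethoxyphenyl)butanoic acid | COc1ccc(OC)c(CCCC(=O)O)c1 | intermediate
5 | 5,8-dimethoxy-3,4-dihydronaphthalen-1(2H)-one | COc1ccc(OC)c2c1CCCC2=O | intermediate
6 | 8-(dichloroboryloxy)-5-methoxy-3,4-dihydronaphthalen-1(2H)-one (boron chelated by the ketone oxygen) | COc1ccc(OB(Cl)Cl)c2c1CCCC2=O | intermediate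
7 | 8-hydroxy-5-methoxy-3,4-dihydronaphthalen-1(2H)-one | COc1ccc(O)c2c1CCCC2=O | intermediate
8 | 5-methoxy-8-(methoxymethoxy)-3,4-dihydronaphthalen-1(2H)-one | COCOc1ccc(OC)c2c1C(=O)CCC2 | intermediate
9 | ethyl formate | CCOC=O | starting material
10 | (2Z)-2-(hydroxymethylidene)-5-methoxy-8-(methoxymethoxy)-3,4-dihydronaphthalen-1(2H)-one | O/C=C1/CCc2c(OC)ccc(OCOC)c2C1=O | intermediate
11 | 1-hydroxy-5-methoxy-8-(methoxymethoxy)naphthalene-2-carbaldehyde | COCOc1ccc(OC)c2ccc(C=O)c(O)c12 | intermediate
12 | 1-[(tert-butyldimethylsilyl)oxy]-5-methoxy-8-(methoxymethoxy)naphthalene-2-carbaldehyde | COCOc1ccc(OC)c2ccc(C=O)c(O[Si](C)(C)C(C)(C)C)c12 | intermediate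
13 | (−)-B-allyldiisopinocampheylborane, isopinocampheyl groups from (+)-α-pinene | C=CCB([C@@H]1C[C@@H]2C[C@H]([C@H]1C)C2(C)C)[C@@H]1C[C@@H]2C[C@H]([C@H]1C)C2(C)C | starting material
14 | (1S)-1-{1-[(tert-butyldimethylsilyl)oxy]-5-methoxy-8-(methoxymethoxy)naphthalen-2-yl}but-3-en-1-yl diisopinocampheylborinate | C=CC[C@H](OB([C@@H]1C[C@@H]2C[C@H]([C@H]1C)C2(C)C)[C@@H]1C[C@@H]2C[C@H]([C@H]1C)C2(C)C)c1ccc2c(OC)ccc(OCOC)c2c1O[Si](C)(C)C(C)(C)C | intermediate
15 | (1S)-1-{1-[(tert-butyldimethylsilyl)oxy]-5-methoxy-8-(methoxymethoxy)naphthalen-2-yl}but-3-en-1-ol | C=CC[C@H](O)c1ccc2c(OC)ccc(OCOC)c2c1O[Si](C)(C)C(C)(C)C | intermediate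
16 | 2-methyl-2-butene | CC=C(C)C | starting material
17 | (1S)-1-{1-[(tert-butyldimethylsilyl)oxy]-5-methoxy-8-(methoxymethoxy)naphthalen-2-yl}-4-methylpent-3-en-1-ol | CC(C)=CC[C@H](O)c1ccc2c(OC)ccc(OCOC)c2c1O[Si](C)(C)C(C)(C)C | intermediate
18 | 2-[(1S)-1-hydroxy-4-methylpent-3-en-1-yl]-5-methoxy-8-(methoxymethoxy)naphthalen-1-ol | CC(C)=CC[C@H](O)c1ccc2c(OC)ccc(OCOC)c2c1O | intermediate
19 | 2-[(1S)-1-hydroxy-4-methylpent-3-en-1-yl]-5-methoxy-8-(methoxymethoxy)naphthalene-1,4-dione | CC(C)=CC[C@H](O)C1=CC(=O)c2c(OC)ccc(OCOC)c2C1=O | intermediate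
20 | 3-methylbut-2-enoic acid | CC(C)=CC(=O)O | starting material
21 | (1S)-1-[5-methoxy-8-(methoxymethoxy)-1,4-dioxo-1,4-dihydronaphthalen-2-yl]-4-methylpent-3-en-1-yl 3-methylbut-2-enoate | CC(C)=CC[C@H](OC(=O)C=C(C)C)C1=CC(=O)c2c(OC)ccc(OCOC)c2C1=O | intermediate
22 | (1S)-1-(8-hydroxy-5-methoxy-1,4-dioxo-1,4-dihydronaphthalen-2-yl)-4-methylpent-3-en-1-yl 3-methylbut-2-enoate | COc1ccc(O)c2c1C(=O)C=C([C@H](CC=C(C)C)OC(=O)C=C(C)C)C2=O | target

**Totals**
Total step count: 14. Longest linear sequence: 14 steps (1 → 22).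

**Steps most likely to fail, with fallbacks**

Step 9 (asymmetric allylboration of a hindered, silyloxy-flanked aldehyde; risk of low conversion or eroded enantiopurity). The fallback sets out from 12 and returns at 17. Allylmagnesium bromide (THF, −78 °C) adds to 12 to give racemic 1-{1-[(tert-butyldimethylsilyl)oxy]-5-methoxy-8-(methoxymethoxy)naphthalen-2-yl}but-3-en-1-ol F1. Cross-metathesis with 16 as in step 10 gives racemic 1-{1-[(tert-butyldimethylsilyl)oxy]-5-methoxy-8-(methoxymethoxy)naphthalen-2-yl}-4-methylpent-3-en-1-ol F2. Dess–Martin periodinane (NaHCO3, CH2Cl2) then gives the aryl ketone 1-{1-[(tert-butyldimethylsilyl)oxy]-5-methoxy-8-(methoxymethoxy)naphthalen-2-yl}-4-methylpent-3-en-1-one F3. Reagent-controlled reduction with (−)-Ipc2BCl (THF, −25 °C; diethanolamine work-up) sets the (S)-carbinol and delivers 17. The carbon–carbon bond is still made by carbonyl allylation, but the stereocentre now comes from ketone reduction.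

Step 12 (direct oxidation of the sensitive ortho-hydroxybenzylic naphthol; risk of low yield or quinone-methide chemistry). The fallback sets out from 18 and returns at 19. PhI(OAc)2 (2.2 equiv) in MeOH at 0 °C oxidises the naphthol in two stages to the quinone monoketal 2-[(1S)-1-hydroxy-4-methylpent-3-en-1-yl]-4,4,5-trimethoxy-8-(methoxymethoxy)naphthalen-1(4H)-one F4. Brief treatment with aqueous oxalic acid in THF unmasks the second carbonyl and gives 19.

Step 14 (final acidic MOM cleavage in the presence of the senecioate and the trisubstituted alkene). The fallback sets out from 19 and returns at 22. The MOM ether is cleaved before the ester exists (dilute HCl, THF–i-PrOH, rt), giving 8-hydroxy-2-[(1S)-1-hydroxy-4-methylpent-3-en-1-yl]-5-methoxynaphthalene-1,4-dione F5. Acylation with 20, DCC and catalytic DMAP then reacts only at the side-chain hydroxyl, because the peri phenol is hydrogen-bonded to the quinone carbonyl, and gives 22 directly.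

**Further compounds**
F1 | step 9 | racemic 1-{1-[(tert-butyldimethylsilyl)oxy]-5-methoxy-8-(methoxymethoxy)naphthalen-2-yl}but-3-en-1-ol | C=CCC(O)c1ccc2c(OC)ccc(OCOC)c2c1O[Si](C)(C)C(C)(C)C
F2 | step 9 | racemic 1-{1-[(tert-butyldimethylsilyl)oxy]-5-methoxy-8-(methoxymethoxy)naphthalen-2-yl}-4-methylpent-3-en-1-ol | CC(C)=CCC(O)c1ccc2c(OC)ccc(OCOC)c2c1O[Si](C)(C)C(C)(C)C
F3 | step 9 | 1-{1-[(tert-butyldimethylsilyl)oxy]-5-methoxy-8-(methoxymethoxy)naphthalen-2-yl}-4-methylpent-3-en-1-one | CC(C)=CCC(=O)c1ccc2c(OC)ccc(OCOC)c2c1O[Si](C)(C)C(C)(C)C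
F4 | step 12 | 2-[(1S)-1-hydroxy-4-methylpent-3-en-1-yl]-4,4,5-trimethoxy-8-(methoxymethoxy)naphthalen-1(4H)-one | CC(C)=CC[C@H](O)C1=CC(OC)(OC)c2c(OC)ccc(OCOC)c2C1=O
F5 | step 14 | 8-hydroxy-2-[(1S)-1-hydroxy-4-methylpent-3-en-1-yl]-5-methoxynaphthalene-1,4-dione | CC(C)=CC[C@H](O)C1=CC(=O)c2c(OC)ccc(O)c2C1=O
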